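(The data were computed from invented constants; the scatter is artificial.)

This closed, stirred vessel holds starting material and reagent, and you read it at 2.5 min.

| flask | starting material | reagent | remark | time |
|---|---|---|---|---|
| south-east | 0.20 mM | 0.31 mM | run made earlier |  |
| west | 0.20 mM | 0.48 mM | run made earlier |  |
| south-west | 0.30 mM | 0.22 mM | run made earlier |  |
| flask | 0.20 mM | 0.220 mM |  | 2.5 min |

- south-east (time / s: starting material / %, first product / %): 12.0: 28.9, 31.3; 30.0: 11.4, 15.2; 60.0: 4.7, 4.7; 90.0: 2.0, 2.4
- west (time / s: starting material / %, first product / %): 10.0: 16.4, 32.6; 15.0: 9.2, 24.1; 40.0: 0.5, 3.8; 90.0: 0, 0.1
- south-west (time / s: starting material / %, first product / %): 25.0: 40.8, 17.6; 50.0: 37.8, 5.7; 60.0: 37.3, 4.8; 90.0: 37.7, 1.1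

(scatter of a reading: 0.5 percentage points)

* amount of starting material at 2.5 min, in percent of the starting material charged
* amount of first product at 2.5 min, in percent of the starting material charged
* amount of other mono adduct at 2.5 min, in percent of the starting material charged
* amount of bis adduct at 2.5 min, in percent of the starting material charged

Climb the time scales from the fastest. In the west run, starting material fell to 16.4% in 10.0 s, a loss constant of 0.181 s⁻¹. Scaled to this flask's reagent, that is a half-life of about 8.37 s. Next, in the south-west run, starting material stays flat near 37.7% while first product keeps falling, with a half-life read as 16.9 s, slower than the first rung. Both are shorter than 2.5 min, so in this flask you expect first product near zero, and the question left is how the reagent was shared.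

Take as the zero of the scale the case where each reagent molecule adds to a fresh molecule of starting material. In this flask c(reagent)/c(starting material) = 1.10, so in that case the reagent charge is more than the starting material needs. But each second addition spends reagent and uses no starting material. Suppose the 0.22 mM of reagent in the south-west run has gone by the flat stretch: it covers 73.3% of that run's starting material, yet the last reading shows 62.3% used, which gives 0.177: this is the second-addition share, bis adduct made per starting material used. Carried to this flask, with its reagent supposed gone as well, the share gives your estimate of 6.55% starting material and 16.6% bis adduct. No reading shows other mono adduct, so you set no number for it.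

The forecast says 8%, 1.2%, 29% and 14%, in the order asked, and of the reagent in this flask it says “second addition eats it”. Your own estimate differs, with less starting material and more bis adduct than the forecast.

The flask gives 13.0%, 0.520%, 5.32% and 21.8%.

    reagent + other mono adduct → bis adduct + by-product (k = 260 M⁻¹ s⁻¹)
    starting material + reagent → first product + by-product (k = 480 M⁻¹ s⁻¹)
    starting material + reagent → other mono adduct + by-product (k = 61.0 M⁻¹ s⁻¹)
    reagent + first product → bis adduct + by-product (k = 260 M⁻¹ s⁻¹)
    first product → over-reaction product (k = 0.0490 s⁻¹)

In the flask the reagent, the limiting reagent here, stands at 1.06% of its charge at 2.50 min, and the flask's second-addition share is 0.251, larger than the 0.177 read in the south-west run. The neighbour flask with 0.34 mM of starting material holds 0% reagent at 2.50 min. Reckoned with 0.177, it should keep 45.0% starting material, and it keeps 43.7%.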